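**Plan**

- Retrosynthesis: the enal is unmasked last from an alkenyl dimethyl acetal. Before that, the angeloyl C–O bond at C1', the acetyl C–O bond at O3 and the exocyclic C=CH2 bond (back to a ketone) are cut.
- Ring B is then opened at C2–C3 and O1–C2. In benzofuran numbering O1, C7a, C3a and the carbinol carbon C3 form the HO–C=C–CHO array of a salicylaldehyde, so only C2, with its acyl-type substituent, has to be inserted as the carbon of a sulfonium ylide ([4+1]).
- Forward: ring A is a para-acylphenol that is reduced, silylated and ortho-formylated; a C2-symmetric thiolane is alkylated with a bromoketo acetal; the annulation closes ring B; methylenation, O3-acetylation, desilylation, angeloylation and acetal hydrolysis finish the molecule.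
- Stereochemistry: C1' (R) comes from asymmetric transfer hydrogenation. C2/C3 trans comes from reversible addition followed by irreversible ring closure, and their absolute sense from the chiral sulfide that leaves in that closure. The Z alkene arrives intact with the acid.

Key step: step 9

Assumption: the route is written for the enantiomer of the trans-dimethylthiolanium group that favours the (2S,3S) ring; the corresponding enantiomer of the diol is used in step 6.

**Route**

Step 1
Reactants: 1 4'-hydroxyacetophenone
Product: 2 1-[4-(tert-butyldimethylsilyloxy)phenyl]ethan-1-one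
Conditions: TBSCl, imidazole, DMF, rt
Reagents that add atoms: tert-butyldimethylsilyl chloride (TBSCl), CC(C)(C)[Si](C)(C)Cl
Why: Imidazole-promoted silylation of the phenol masks the acidic OH, which would otherwise retard hydride transfer to the ketone and labilise the later benzylic carbinol.

Step 2
Reactants: 2 1-[4-(tert-butyldimethylsilyloxy)phenyl]ethan-1-one
Product: 3 (1R)-1-[4-(tert-butyldimethylsilyloxy)phenyl]ethan-1-ol
Conditions: RuCl(p-cymene)[(R,R)-TsDPEN] (cat.), HCO2H–Et3N (5:2), 30 °C
Reagents that add atoms: none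
Why: Noyori asymmetric transfer hydrogenation of an aryl methyl ketone, in which the (R,R)-TsDPEN ligand directs hydride to the face that gives the (R)-1-arylethanol and loss of CO2 makes the reduction irreversible.

Step 3
Reactants: 3 (1R)-1-[4-(tert-butyldimethylsilyloxy)phenyl]ethan-1-ol
Product: 4 tert-butyl{4-[(1R)-1-(tert-butyldimethylsilyloxy)ethyl]phenoxy}dimethylsilane
Conditions: TBSCl, imidazole, DMF, rt
Reagents that add atoms: tert-butyldimethylsilyl chloride (TBSCl), CC(C)(C)[Si](C)(C)Cl
Why: Silyl ether formation at the secondary benzylic alcohol makes only an O–Si bond, so the (R) centre is untouched and is carried as a poor leaving group through the phenoxide chemistry that follows.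

Step 4
Reactants: 4 tert-butyl{4-[(1R)-1-(tert-butyldimethylsilyloxy)ethyl]phenoxy}dimethylsilane
Product: 5 4-[(1R)-1-(tert-butyldimethylsilyloxy)ethyl]phenol
Conditions: Cs2CO3 (0.5 equiv), DMF–H2O (10:1), rt
Reagents that add atoms: none
Why: Chemoselective carbonate-mediated hydrolysis of the aryl silyl ether, which is cleaved far faster than the alkyl silyl ether because phenoxide is the better leaving group at silicon.

Step 5
Reactants: 5 4-[(1R)-1-(tert-butyldimethylsilyloxy)ethyl]phenol
Product: 6 5-[(1R)-1-(tert-butyldimethylsilyloxy)ethyl]-2-hydroxybenzaldehyde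
Conditions: MgCl2, Et3N, (CH2O)n, THF, reflux
Reagents that add atoms: paraformaldehyde (as formaldehyde), C=O
Why: Magnesium-mediated ortho-formylation (Casnati–Skattebøl), in which the magnesium phenoxide delivers formaldehyde to an ortho position (para is blocked) and a second formaldehyde oxidises the benzylic alkoxide by hydride transfer, while the silyloxide at C1' is too poor a leaving group for quinone methide formation, so the (R) centre should persist.

Step 6
Reactants: 7 hexane-2,5-diol (C2-symmetric, one enantiomer)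
Product: 8 hexane-2,5-diyl dimethanesulfonate (C2-symmetric)
Conditions: MsCl, Et3N, CH2Cl2, 0 °C
Reagents that add atoms: methanesulfonyl chloride (MsCl), CS(=O)(=O)Cl
Why: O-sulfonylation of both secondary alcohols occurs with retention because no C–O bond is broken.

Step 7
Reactants: 8 hexane-2,5-diyl dimethanesulfonate (C2-symmetric)
Product: 9 trans-2,5-dimethylthiolane
Conditions: Na2S·9H2O, EtOH–H2O, rt → 40 °C
Reagents that add atoms: sodium sulfide (Na2S·9H2O), [Na+].[Na+].[S-2]
Why: Twofold SN2 thioetherification (the second displacement a 5-exo-tet closure) inverts both carbinol carbons, so the enantiopure dimesylate gives the trans, C2-symmetric thiolane.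

Step 8
Reactants: 9 trans-2,5-dimethylthiolane; 10 3-bromo-1,1-dimethoxypropan-2-one
Product: 11 trans-1-(3,3-dimethoxy-2-oxopropyl)-2,5-dimethylthiolan-1-ium bromide
Conditions: acetone (concentrated), rt, dark
Reagents that add atoms: none
Why: SN2 S-alkylation of a dialkyl sulfide by an α-bromo ketone, and because the thiolane is C2-symmetric its two sulfur lone pairs are equivalent and a single sulfonium salt results.

Step 9
Reactants: 6 5-[(1R)-1-(tert-butyldimethylsilyloxy)ethyl]-2-hydroxybenzaldehyde; 11 trans-1-(3,3-dimethoxy-2-oxopropyl)-2,5-dimethylthiolan-1-ium bromide (enantiomer chosen for the ring configuration of 13)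
Product: 13 1-[(2S,3S)-5-[(1R)-1-(tert-butyldimethylsilyloxy)ethyl]-3-hydroxy-2,3-dihydro-1-benzofuran-2-yl]-2,2-dimethoxyethan-1-one, via sulfonium ylide 12 (not isolated)
Conditions: K2CO3 (powdered), MeCN, 0 °C → rt
Reagents that add atoms: none
Why: Proposed new method: K2CO3 converts salt 11 into the ketone-stabilised ylide 12, whose carbon adds reversibly to the formyl carbon of 6 (C2–C3 bond), and after proton transfer the phenoxide displaces the thiolane from C2 with inversion (O1–C2 bond), closing ring B in a 5-exo-tet mode. The closest known chemistry is the racemic, trans-selective [4+1] annulation of salicylaldehydes with carbonyl-stabilised sulfonium ylides to 2-acyl-2,3-dihydrobenzofuran-3-ols, together with the use of C2-symmetric 2,5-dimethylthiolanium ylides as chiral leaving groups in epoxidation. Because the addition is reversible and C2–H of the adducts is acidic, the betaines interconvert and the ring closure is rate- and stereodetermining: the trans C2/C3 relationship follows from the less crowded closure (and from base equilibration at C2 of the product), while the absolute configuration at C3, and with it C2, is fixed by the dimethylthiolanium group still bound to C2 in the diastereomeric closure transition states. The remote (R)-carbinol gives no useful bias, but it turns the unwanted ring enantiomer into a diastereomer that chromatography can remove. The step needs C-attack of the ylide on the aldehyde to outrun O-alkylation of the phenoxide by the salt, which would bypass sulfide control; the hydrogen-bond-activated formyl group, the hindered α-branched sulfonium centre and the low temperature should secure this, and the silyl ether and dimethyl acetal are inert to carbonate.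

Step 10
Reactants: 13 1-[(2S,3S)-5-[(1R)-1-(tert-butyldimethylsilyloxy)ethyl]-3-hydroxy-2,3-dihydro-1-benzofuran-2-yl]-2,2-dimethoxyethan-1-one
Product: 16 (2R,3S)-5-[(1R)-1-(tert-butyldimethylsilyloxy)ethyl]-2-(3,3-dimethoxyprop-1-en-2-yl)-2,3-dihydro-1-benzofuran-3-ol, via trimethylsilyl ether ketone 14 (not isolated), via trimethylsilyl ether alkene 15 (not isolated)
Conditions: TMSCl, Et3N, CH2Cl2, 0 °C; then Cp2TiMe2, toluene–THF, 65 °C, dark; then K2CO3 (cat.), MeOH, 0 °C
Reagents that add atoms: bis(cyclopentadienyl)dimethyltitanium (Cp2TiMe2), C[Ti](C)(C1C=CC=C1)C1C=CC=C1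
Why: Petasis methylenation, in which heated Cp2TiMe2 loses methane to give Cp2Ti=CH2 that converts the ketone into the 1,1-disubstituted alkene through an oxatitanacyclobutane under non-basic conditions that leave the acidic C2–H, the acetal and the silyl ethers alone, the transient trimethylsilyl ether (removed afterwards by carbonate methanolysis) keeping the C3 hydroxyl from consuming the reagent or opening the ring by retro-aldol cleavage.

Step 11
Reactants: 16 (2R,3S)-5-[(1R)-1-(tert-butyldimethylsilyloxy)ethyl]-2-(3,3-dimethoxyprop-1-en-2-yl)-2,3-dihydro-1-benzofuran-3-ol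
Product: 17 (2R,3S)-5-[(1R)-1-(tert-butyldimethylsilyloxy)ethyl]-2-(3,3-dimethoxyprop-1-en-2-yl)-2,3-dihydro-1-benzofuran-3-yl acetate
Conditions: Ac2O, pyridine, DMAP (cat.), CH2Cl2, 0 °C → rt
Reagents that add atoms: acetic anhydride, CC(=O)OC(C)=O
Why: DMAP-catalysed O-acylation of the secondary C3 alcohol proceeds without C–O cleavage, and with the ketone already converted into the alkene there is no acidic C2–H left to drive β-elimination to the aromatic benzofuran.

Step 12
Reactants: 17 (2R,3S)-5-[(1R)-1-(tert-butyldimethylsilyloxy)ethyl]-2-(3,3-dimethoxyprop-1-en-2-yl)-2,3-dihydro-1-benzofuran-3-yl acetate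
Product: 18 (2R,3S)-2-(3,3-dimethoxyprop-1-en-2-yl)-5-[(1R)-1-hydroxyethyl]-2,3-dihydro-1-benzofuran-3-yl acetate
Conditions: Bu4NF, AcOH, THF, 0 °C → rt
Reagents that add atoms: none
Why: Fluoride-induced desilylation driven by Si–F bond formation, with acetic acid buffering the basicity so that the C3 acetate and the acetal should survive and the C1' centre is not touched.

Step 13
Reactants: 18 (2R,3S)-2-(3,3-dimethoxyprop-1-en-2-yl)-5-[(1R)-1-hydroxyethyl]-2,3-dihydro-1-benzofuran-3-yl acetate; 19 angelic acid, (2Z)-2-methylbut-2-enoic acid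
Product: 21 (1R)-1-[(2R,3S)-3-(acetyloxy)-2-(3,3-dimethoxyprop-1-en-2-yl)-2,3-dihydro-1-benzofuran-5-yl]ethyl (2Z)-2-methylbut-2-enoate, via angelic 2,4,6-trichlorobenzoic anhydride 20 (not isolated)
Conditions: 19, 2,4,6-trichlorobenzoyl chloride, Et3N, toluene, rt; then 18, toluene, 70 °C (no DMAP)
Reagents that add atoms: none
Why: Yamaguchi esterification, in which the alcohol attacks the mixed anhydride at the angeloyl carbonyl because the aroyl carbonyl is shielded by its two ortho chlorines, and leaving out DMAP avoids the conjugate addition–elimination that turns angelates into tiglates, so the Z geometry and the C1' configuration (O-acylation only) should be retained.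

Step 14
Reactants: 21 (1R)-1-[(2R,3S)-3-(acetyloxy)-2-(3,3-dimethoxyprop-1-en-2-yl)-2,3-dihydro-1-benzofuran-5-yl]ethyl (2Z)-2-methylbut-2-enoate
Product: 22 (1R)-1-[(2R,3S)-3-(acetyloxy)-2-(3-oxoprop-1-en-2-yl)-2,3-dihydro-1-benzofuran-5-yl]ethyl (2Z)-2-methylbut-2-enoate
Conditions: oxalic acid (5% aq.), SiO2, CH2Cl2, rt
Reagents that add atoms: water, O
Why: Acid-catalysed acetal hydrolysis, which for this 2-alkenyl dimethyl acetal passes through a stabilised allylic oxocarbenium ion, so the weak heterogeneous acid of oxalic acid on wet silica should suffice and spare the two benzylic esters and the Z enoate.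

**Compound list**

1 | 4'-hydroxyacetophenone | CC(=O)c1ccc(O)cc1 | starting material
2 | 1-[4-(tert-butyldimethylsilyloxy)phenyl]ethan-1-one | CC(=O)c1ccc(O[Si](C)(C)C(C)(C)C)cc1 | intermediate
3 | (1R)-1-[4-(tert-butyldimethylsilyloxy)phenyl]ethan-1-ol | C[C@@H](O)c1ccc(O[Si](C)(C)C(C)(C)C)cc1 | intermediate
4 | tert-butyl{4-[(1R)-1-(tert-butyldimethylsilyloxy)ethyl]phenoxy}dimethylsilane | C[C@@H](O[Si](C)(C)C(C)(C)C)c1ccc(O[Si](C)(C)C(C)(C)C)cc1 | intermediate
5 | 4-[(1R)-1-(tert-butyldimethylsilyloxy)ethyl]phenol | C[C@@H](O[Si](C)(C)C(C)(C)C)c1ccc(O)cc1 | intermediate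
6 | 5-[(1R)-1-(tert-butyldimethylsilyloxy)ethyl]-2-hydroxybenzaldehyde | C[C@@H](O[Si](C)(C)C(C)(C)C)c1ccc(O)c(C=O)c1 | intermediate
7 | hexane-2,5-diol (C2-symmetric, one enantiomer; stereochemistry not shown in the SMILES of 7–9, 11 and 12) | CC(O)CCC(C)O | starting material
8 | hexane-2,5-diyl dimethanesulfonate (C2-symmetric) | CC(OS(C)(=O)=O)CCC(C)OS(C)(=O)=O | intermediate
9 | trans-2,5-dimethylthiolane | CC1CCC(C)S1 | intermediate
10 | 3-bromo-1,1-dimethoxypropan-2-one | COC(OC)C(=O)CBr | starting material
11 | trans-1-(3,3-dimethoxy-2-oxopropyl)-2,5-dimethylthiolan-1-ium bromide | CC1CCC(C)[S+]1CC(=O)C(OC)OC.[Br-] | intermediate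
12 | 3,3-dimethoxy-1-(trans-2,5-dimethylthiolan-1-ium-1-yl)-2-oxopropan-1-ide (sulfonium ylide, not isolated) | CC1CCC(C)[S+]1[CH-]C(=O)C(OC)OC | intermediate
13 | 1-[(2S,3S)-5-[(1R)-1-(tert-butyldimethylsilyloxy)ethyl]-3-hydroxy-2,3-dihydro-1-benzofuran-2-yl]-2,2-dimethoxyethan-1-one (2,3-trans) | COC(OC)C(=O)[C@H]1Oc2ccc([C@@H](C)O[Si](C)(C)C(C)(C)C)cc2[C@@H]1O | intermediate
14 | 1-[(2S,3S)-5-[(1R)-1-(tert-butyldimethylsilyloxy)ethyl]-3-(trimethylsilyloxy)-2,3-dihydro-1-benzofuran-2-yl]-2,2-dimethoxyethan-1-one (not isolated) | COC(OC)C(=O)[C@H]1Oc2ccc([C@@H](C)O[Si](C)(C)C(C)(C)C)cc2[C@@H]1O[Si](C)(C)C | intermediate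
15 | tert-butyl{(1R)-1-[(2R,3S)-2-(3,3-dimethoxyprop-1-en-2-yl)-3-(trimethylsilyloxy)-2,3-dihydro-1-benzofuran-5-yl]ethoxy}dimethylsilane (not isolated) | COC(OC)C(=C)[C@H]1Oc2ccc([C@@H](C)O[Si](C)(C)C(C)(C)C)cc2[C@@H]1O[Si](C)(C)C | intermediate
16 | (2R,3S)-5-[(1R)-1-(tert-butyldimethylsilyloxy)ethyl]-2-(3,3-dimethoxyprop-1-en-2-yl)-2,3-dihydro-1-benzofuran-3-ol | COC(OC)C(=C)[C@H]1Oc2ccc([C@@H](C)O[Si](C)(C)C(C)(C)C)cc2[C@@H]1O | intermediate
17 | (2R,3S)-5-[(1R)-1-(tert-butyldimethylsilyloxy)ethyl]-2-(3,3-dimethoxyprop-1-en-2-yl)-2,3-dihydro-1-benzofuran-3-yl acetate | COC(OC)C(=C)[C@H]1Oc2ccc([C@@H](C)O[Si](C)(C)C(C)(C)C)cc2[C@@H]1OC(C)=O | intermediate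
18 | (2R,3S)-2-(3,3-dimethoxyprop-1-en-2-yl)-5-[(1R)-1-hydroxyethyl]-2,3-dihydro-1-benzofuran-3-yl acetate | COC(OC)C(=C)[C@H]1Oc2ccc([C@@H](C)O)cc2[C@@H]1OC(C)=O | intermediate
19 | angelic acid, (2Z)-2-methylbut-2-enoic acid | C/C=C(/C)C(=O)O | starting material
20 | (2Z)-2-methylbut-2-enoic 2,4,6-trichlorobenzoic anhydride (not isolated) | C/C=C(/C)C(=O)OC(=O)c1c(Cl)cc(Cl)cc1Cl | intermediate
21 | (1R)-1-[(2R,3S)-3-(acetyloxy)-2-(3,3-dimethoxyprop-1-en-2-yl)-2,3-dihydro-1-benzofuran-5-yl]ethyl (2Z)-2-methylbut-2-enoate | COC(OC)C(=C)[C@H]1Oc2ccc([C@@H](C)OC(=O)/C(C)=C\C)cc2[C@@H]1OC(C)=O | intermediate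
22 | (1R)-1-[(2R,3S)-3-(acetyloxy)-2-(3-oxoprop-1-en-2-yl)-2,3-dihydro-1-benzofuran-5-yl]ethyl (2Z)-2-methylbut-2-enoate | C=C(C=O)[C@H]1Oc2ccc([C@@H](C)OC(=O)/C(C)=C\C)cc2[C@@H]1OC(C)=O | target

**Step count**

Total: 14 steps. Longest linear sequence: 11 steps (steps 1–5, then 9–14); the sulfonium salt is made in 3 steps (6–8) on a side branch.

**Steps most likely to fail**

Step 9 (proposed new method). The thiolanium group may discriminate poorly between the two faces in the ring closure, or O-alkylation of the phenoxide by the salt followed by an uncontrolled aldol closure may erode sulfide control. In that case ring B is built without reagent control. Aldehyde 6 is treated under the same carbonate conditions with the achiral salt 1-(3,3-dimethoxy-2-oxopropyl)thiolan-1-ium bromide F1, made from thiolane and bromoketone 10 in acetone. This is the established trans-selective annulation and should give 13 together with its ring-enantiomeric trans isomer 1-[(2R,3R)-5-[(1R)-1-(tert-butyldimethylsilyloxy)ethyl]-3-hydroxy-2,3-dihydro-1-benzofuran-2-yl]-2,2-dimethoxyethan-1-one F2. Because C1' is already (R), F2 is a diastereomer of 13 and is removed by chromatography (preparative HPLC if needed). The route resumes at 13.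

Step 10. Heating with the titanium reagent may cause retro-aldol ring opening or elimination toward the aromatic benzofuran, or the transient silyl ether may be lost before the carbonyl is converted. The methylene carbon is then introduced by addition–elimination instead of a metal carbene. Trimethylsilyl ether 14 is isolated and treated with Me3SiCH2Li/CeCl3 (THF, −78 °C); the weakly basic organocerium adds to the enolisable ketone to give the β-hydroxysilane 2-[(2S,3S)-5-[(1R)-1-(tert-butyldimethylsilyloxy)ethyl]-3-(trimethylsilyloxy)-2,3-dihydro-1-benzofuran-2-yl]-1,1-dimethoxy-3-(trimethylsilyl)propan-2-ol F3 (either epimer at the new carbinol). KH (THF, 0 °C) then induces the syn-elimination of a Peterson olefination to give trimethylsilyl ether alkene 15, which rejoins the route before the methanolysis to 16.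

Step 13. The activated angeloyl unit may isomerise from Z to E, or the electron-rich benzylic alcohol may ionise during the warm acylation. The Z alkene is then built on the ester. Alcohol 18 is esterified (DCC, DMAP cat., CH2Cl2, 0 °C; Steglich conditions) with 2-[bis(2,2,2-trifluoroethoxy)phosphoryl]propanoic acid to give (1R)-1-[(2R,3S)-3-(acetyloxy)-2-(3,3-dimethoxyprop-1-en-2-yl)-2,3-dihydro-1-benzofuran-5-yl]ethyl 2-[bis(2,2,2-trifluoroethoxy)phosphoryl]propanoate F4 (either epimer at the phosphonate carbon). Still–Gennari olefination (KN(SiMe3)2, 18-crown-6, THF, −78 °C, then acetaldehyde) should give the Z-trisubstituted enoate 21, where the route continues.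

**Further compounds**

F1 | step 9 | 1-(3,3-dimethoxy-2-oxopropyl)thiolan-1-ium bromide | COC(OC)C(=O)C[S+]1CCCC1.[Br-]
F2 | step 9 | 1-[(2R,3R)-5-[(1R)-1-(tert-butyldimethylsilyloxy)ethyl]-3-hydroxy-2,3-dihydro-1-benzofuran-2-yl]-2,2-dimethoxyethan-1-one | COC(OC)C(=O)[C@@H]1Oc2ccc([C@@H](C)O[Si](C)(C)C(C)(C)C)cc2[C@H]1O
F3 | step 10 | 2-[(2S,3S)-5-[(1R)-1-(tert-butyldimethylsilyloxy)ethyl]-3-(trimethylsilyloxy)-2,3-dihydro-1-benzofuran-2-yl]-1,1-dimethoxy-3-(trimethylsilyl)propan-2-ol | COC(OC)C(O)(C[Si](C)(C)C)[C@H]1Oc2ccc([C@@H](C)O[Si](C)(C)C(C)(C)C)cc2[C@@H]1O[Si](C)(C)C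
F4 | step 13 | (1R)-1-[(2R,3S)-3-(acetyloxy)-2-(3,3-dimethoxyprop-1-en-2-yl)-2,3-dihydro-1-benzofuran-5-yl]ethyl 2-[bis(2,2,2-trifluoroethoxy)phosphoryl]propanoate | COC(OC)C(=C)[C@H]1Oc2ccc([C@@H](C)OC(=O)C(C)P(=O)(OCC(F)(F)F)OCC(F)(F)F)cc2[C@@H]1OC(C)=O
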